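## The problem

Target 14 is an achiral meta-depside. Ring A is a 2,4-dihydroxy-6-propylbenzoyl group. Ring B is a benzoic acid with the carboxyl on C1, OMe on C2, the ester oxygen on C3, OH on C4, H on C5 and propyl on C6.

There is no stereocentre and no ring fusion, so the difficulty is positional. Ring B is pentasubstituted, and its three neighbouring oxygens must end as three different functions.

The inherent reactivity of a 2,3,4-trihydroxybenzoate runs against all three. C4–OH (para to the carboxyl, open) reacts first but must stay free. C2–OH (chelated to the carboxyl) reacts last but must be methylated. C3–OH (flanked on both sides) must take the bulkiest group.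

The ester joins a 2,6-disubstituted benzoic acid to a 2,6-disubstituted phenol, the worst case for acyl transfer.

Several groups are sensitive:
- The aryl ester does not survive hydroxide or alkoxide, so the C1 acid cannot be freed by saponification.
- Both ortho-oxygenated benzoic acids lose CO2 on heating or in strong acid.
- Under base, C4–OH can take over the acyl group. The C3 ester is the ester of the least acidic phenol, so it should be the stable isomer.

The feature that opens the problem lies in ring B. The run C2–C3–C4–C5 has the oxidation pattern of an acetoacetic ester oxygenated at its α carbon: C2 is the ester carbon, C3 the α carbon, C4 the ketone carbon and C5 the methyl carbon. C6–C1, with propyl and carboxyl, is hex-2-ynoic acid.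

That α carbon is sp3 and can carry a leaving group. The C3–O bond can therefore be made by SN2, with the ring A carboxylate as nucleophile, before ring B exists. Ring B is then closed around it.

## Retrosynthesis

**14 ⇒ 13 ⇒ 12.** The benzyl–oxygen bond of the C1 ester and three O–Si bonds are cut. A benzyl ester is preferred to a methyl ester because only a neutral release of the acid spares the depside link. The silyl ethers cost no step of their own, since they arrive with the silylation that makes the diene. The forward steps are a buffered fluoride cleavage and a hydrogenolysis.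

**12 ⇒ 11.** The O–CH3 bond at C2 is cut. In 11 the C2 hydroxyl is the only free hydroxyl of the molecule, so the least reactive oxygen of ring B is methylated without competition. The forward reaction must be neutral, so that aryl silyl ethers and the neighbouring ester stay in place.

**11 ⇒ 6 + 8 (through 10 and 9).** The bonds C1–C2 and C5–C6 of ring B are cut.
- Every other pair of ring bonds would put the acyloxy carbon at a diene terminus or would need an oxygenated alkyne.
- This pair alone gives a diene 6 that holds all three oxygens and a plain alkynoate 8, with matched polarity.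
- A pentasubstituted arene with three differentiated oxygens and a hindered aryl ester falls back to an open-chain enol ester and a six-carbon alkyne.
- The forward reaction must give one regiochemistry and an aromatisation that leaves the three oxygens distinguishable.

**6 ⇒ 4 ⇒ 3 (through 5).** Four O–Si bonds are cut. Three TBS groups go on first, to the two phenols of ring A and to the ketone enol. One TMS group goes on last, to the ester enolate 5. The different silyl groups mark which oxygen is unmasked after the cycloaddition. The precursor 3 is an ordinary β-keto ester.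

**3 ⇒ 1 + 2.** The alkyl–oxygen bond O–C3 is cut, not the acyl–oxygen bond beside it. The hindered carbonyl group of ring A is never attacked. Acid 1 acts as the nucleophile at its remote oxygen, on a doubly activated secondary chloride 2. Both precursors are catalogue compounds, and the phenols of 1 need no protection.

**8 ⇒ 7.** The benzyl–oxygen bond is cut. A simple carboxylate alkylation of hex-2-ynoic acid 7 is asked for.

## Roads not taken

**Alternative 1:** the acyl–oxygen bond of the depside ester is cut. This is the obvious route.
- Forward: 2,4-bis(benzyloxy)-6-propylbenzoic acid A1 is coupled with benzyl 4-(benzyloxy)-3-hydroxy-2-methoxy-6-propylbenzoate A2, using trifluoroacetic anhydride or carbodiimide/DMAP. This gives the perbenzylated depside A3, which is hydrogenolysed.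
- All the difficulty moves into A2. Its C3 oxygen must be introduced on a resorcylate by formylation and Dakin oxidation or a similar sequence. Its three oxygens must then be told apart by protection steps that go against their natural order of reactivity.
- The coupling then meets hindrance on both partners.
- The chosen plan needs no aromatic substitution on ring B, no separate phenol protection and no acyl transfer.

**Alternative 2:** C3–O is cut on a partly saturated ring B, which is aromatised late.
- Forward: benzyl 2,4-dioxo-6-propylcyclohexane-1-carboxylate A4 comes from a Michael–Claisen reaction of dibenzyl malonate with hept-3-en-2-one. It takes a diazo group at C3, its only CH2 between two carbonyl groups, to give A5.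
- Rh2(OAc)4-catalysed O–H insertion of A1 gives the 3-acyloxy dione A6, which is dehydrogenated.
- The site of oxygenation and the hindered ester are solved well. C2–O and C4–O, however, come out as the two ends of one enolised diketone.
- After aromatisation the chelated C2–OH can be methylated only after C4–OH has been protected under base.
- The dehydrogenation must spare an enol ester and electron-rich arenes, and A1 itself takes several steps. The chosen plan differentiates all three oxygens in the ring-forming step and needs no oxidation.

**Alternative 3:** C6–propyl and C1–carboxyl are cut together through an aryne.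
- Forward: 1,2-bis(benzyloxy)-5-chloro-3-methoxybenzene A7 is converted with a lithium amide into aryne A8. A propyl-metal adds at C6, remote from the methoxy group, and the aryl anion beside the methoxy group takes up CO2 to give acid A9.
- The orientation on A8 is sound. In A7, however, both hydrogens next to chlorine are flanked by an alkoxy group. The isomeric aryne therefore forms as well and leads to the regioisomeric acid A10.
- The step places only the two easy substituents. The differentiation of C3–O from C4–O and the hindered esterification remain as in Alternative 1.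

Key step: step 5

Assumption: acid 1 is taken as a catalogue compound. The double-bond geometries of 4, 5 and 6 are left undefined because they are lost when ring B forms.

## Steps

TBS = tert-butyldimethylsilyl, TMS = trimethylsilyl.

Step 1
Reactants: 1 2,4-dihydroxy-6-propylbenzoic acid; 2 methyl 2-chloro-3-oxobutanoate (racemic)
Product: 3 methyl 2-[(2,4-dihydroxy-6-propylbenzoyl)oxy]-3-oxobutanoate (racemic, keto–enol mixture)
Conditions: KHCO3 (1.0 equiv), DMF, rt to 40 °C
Reagents that add atoms: none
Why: SN2 displacement of a doubly activated secondary chloride by a carboxylate, a known route to 2-acyloxyacetoacetates; the crowding around the carbonyl group of 1 does not matter because the new bond forms at the sp3 carbon of 2. One equivalent of KHCO3 ionises only the carboxyl group, so the phenols are not alkylated and 2 is not enolised. The new stereocentre is racemic and labile, and it disappears in step 2.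

Step 2
Reactants: 3 methyl 2-[(2,4-dihydroxy-6-propylbenzoyl)oxy]-3-oxobutanoate
Product: 4 methyl 2-({2,4-bis[(tert-butyldimethylsilyl)oxy]-6-propylbenzoyl}oxy)-3-[(tert-butyldimethylsilyl)oxy]but-2-enoate (E/Z mixture)
Conditions: TBSOTf (3.3 equiv), Et3N, CH2Cl2, 0 °C to rt
Reagents that add atoms: tert-butyldimethylsilyl trifluoromethanesulfonate, CC(C)(C)[Si](C)(C)OS(=O)(=O)C(F)(F)F
Why: Silyl triflate/amine silylation caps both phenols (the chelated one included) and turns the β-keto ester into its conjugated silyl enol ether by soft enolisation, all in one operation. The limited amount of triflate keeps the ester carbonyl group unsilylated.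

Step 3
Reactants: 4 methyl 2-({2,4-bis[(tert-butyldimethylsilyl)oxy]-6-propylbenzoyl}oxy)-3-[(tert-butyldimethylsilyl)oxy]but-2-enoate
Product: 6 3-[(tert-butyldimethylsilyl)oxy]-1-methoxy-1-[(trimethylsilyl)oxy]buta-1,3-dien-2-yl 2,4-bis[(tert-butyldimethylsilyl)oxy]-6-propylbenzoate, via lithium dienolate 5 (not isolated)
Conditions: TMSCl (1.3 equiv), then LiN(iPr)2 (LDA, 1.1 equiv), THF, −78 °C to 0 °C; pentane, filtration, used crude
Reagents that add atoms: chlorotrimethylsilane, C[Si](C)(C)Cl
Why: γ-Deprotonation of a 3-silyloxybut-2-enoate and O-silylation of the extended ester enolate 5 is the standard way to 1-alkoxy-1,3-bis(silyloxy)buta-1,3-dienes. The labile TMS group is placed on purpose on the oxygen that becomes C2–O of ring B. The 2,6-disubstituted aroyl carbonyl group is shielded from amide and enolate, and TMSCl present from the start traps 5 as it forms.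

Step 4
Reactants: 7 hex-2-ynoic acid
Product: 8 benzyl hex-2-ynoate
Conditions: BnBr, KHCO3, DMF, rt
Reagents that add atoms: benzyl bromide, BrCc1ccccc1
Why: Carboxylate alkylation. The weak base avoids isomerisation of the alkynoate to the allenoate.

Step 5
Reactants: 6 3-[(tert-butyldimethylsilyl)oxy]-1-methoxy-1-[(trimethylsilyl)oxy]buta-1,3-dien-2-yl 2,4-bis[(tert-butyldimethylsilyl)oxy]-6-propylbenzoate; 8 benzyl hex-2-ynoate
Product: 11 benzyl 3-({2,4-bis[(tert-butyldimethylsilyl)oxy]-6-propylbenzoyl}oxy)-4-[(tert-butyldimethylsilyl)oxy]-2-hydroxy-6-propylbenzoate, via cyclohexa-1,4-diene cycloadduct 9 (not isolated), via aryl trimethylsilyl ether 10 (not isolated)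
Conditions: 6 (1.5 equiv), toluene (concentrated), 120 °C, sealed tube; then aq. citric acid, THF, rt
Reagents that add atoms: none
Why: This is a Diels–Alder reaction with aromatisation, the reaction type by which 1,1-dioxygenated 3-silyloxybuta-1,3-dienes and alk-2-ynoates give 6-alkyl-2,4-dioxygenated benzoates. The [4+2] addition is concerted but strongly asynchronous: the CH2 terminus of 6, where the donor effects of the oxygens on diene C1 and C3 add up (largest HOMO coefficient), bonds ahead to the propyl-bearing β carbon of 8 (largest LUMO coefficient), and the ketene acetal carbon closes on the α carbon to give 9. Ring B is thus closed as a six-membered carbocycle by an intermolecular [4+2] cycloaddition that forms C5–C6 and C1–C2, and no other ring is formed. Cycloadduct 9 loses methanol from the C2 mixed ketal and the C5 methylene group (a 1,4-elimination driven by aromatisation) to give 10, whose labile aryl TMS ether is hydrolysed by aqueous citric acid while the three aryl TBS ethers stay. The only stereocentre formed (C2 of 9, racemic) is destroyed in this elimination, and the double-bond geometry of 6 has no consequence. The step needs regioselectivity, which the matched polarisation secures (the weakly donating aroyloxy group on diene C2 opposes it only slightly), and it needs three different oxygens, which their origin secures: the ketene acetal oxygen becomes the free phenol, the enol ester oxygen the depside ester, and the enol TBS ether the aryl TBS ether. Any part of 9 that loses trimethylsilanol in place of methanol gives 12, the product of step 6, so both modes of aromatisation converge. The enol ester of the hindered acid has no acidic hydrogen and no nucleophile nearby and should stand the heating, and the excess of 6 makes up for what the liberated methanol desilylates.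

Step 6
Reactants: 11 benzyl 3-({2,4-bis[(tert-butyldimethylsilyl)oxy]-6-propylbenzoyl}oxy)-4-[(tert-butyldimethylsilyl)oxy]-2-hydroxy-6-propylbenzoate
Product: 12 benzyl 3-({2,4-bis[(tert-butyldimethylsilyl)oxy]-6-propylbenzoyl}oxy)-4-[(tert-butyldimethylsilyl)oxy]-2-methoxy-6-propylbenzoate
Conditions: MeOH, PPh3, DIAD, THF, 0 °C to rt
Reagents that add atoms: methanol, CO
Why: Mitsunobu etherification. Compound 11 has a single free hydroxyl, and 2-hydroxybenzoates are competent acidic partners. The substitution takes place at an unhindered methyl carbon. The neutral medium leaves the aryl silyl ethers and both esters alone and keeps the phenoxide too short-lived for an acyl shift from C3–O.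

Step 7
Reactants: 12 benzyl 3-({2,4-bis[(tert-butyldimethylsilyl)oxy]-6-propylbenzoyl}oxy)-4-[(tert-butyldimethylsilyl)oxy]-2-methoxy-6-propylbenzoate
Product: 13 benzyl 3-[(2,4-dihydroxy-6-propylbenzoyl)oxy]-4-hydroxy-2-methoxy-6-propylbenzoate
Conditions: Bu4NF (3.3 equiv), AcOH (3.3 equiv), THF, 0 °C
Reagents that add atoms: none
Why: Fluoride cleavage of aryl silyl ethers, buffered with acetic acid so that no phenoxide persists. The ester of a 2,6-disubstituted acid resists attack. The acyl group should stay on C3–O because C4–OH, para to the ester group, is the more acidic phenol and its ester would be the less stable one.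

Step 8
Reactants: 13 benzyl 3-[(2,4-dihydroxy-6-propylbenzoyl)oxy]-4-hydroxy-2-methoxy-6-propylbenzoate
Product: 14 3-[(2,4-dihydroxy-6-propylbenzoyl)oxy]-4-hydroxy-2-methoxy-6-propylbenzoic acid
Conditions: H2 (1 atm), Pd/C, EtOAc, rt
Reagents that add atoms: none
Why: Hydrogenolysis of the benzyl ester frees the hindered acid at room temperature in neutral medium. This avoids both cleavage of the depside ester and decarboxylation.

## Compound list

1 | 2,4-dihydroxy-6-propylbenzoic acid | CCCc1cc(O)cc(O)c1C(=O)O | starting material
2 | methyl 2-chloro-3-oxobutanoate (racemic) | COC(=O)C(Cl)C(C)=O | starting material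
3 | methyl 2-[(2,4-dihydroxy-6-propylbenzoyl)oxy]-3-oxobutanoate (racemic) | CCCc1cc(O)cc(O)c1C(=O)OC(C(C)=O)C(=O)OC | intermediate
4 | methyl 2-({2,4-bis[(tert-butyldimethylsilyl)oxy]-6-propylbenzoyl}oxy)-3-[(tert-butyldimethylsilyl)oxy]but-2-enoate (E/Z mixture) | CCCc1cc(O[Si](C)(C)C(C)(C)C)cc(O[Si](C)(C)C(C)(C)C)c1C(=O)OC(C(=O)OC)=C(C)O[Si](C)(C)C(C)(C)C | intermediate
5 | lithium dienolate of 4 (lithium 2-aroyloxy-3-[(tert-butyldimethylsilyl)oxy]-1-methoxybuta-1,3-dien-1-olate) | CCCc1cc(O[Si](C)(C)C(C)(C)C)cc(O[Si](C)(C)C(C)(C)C)c1C(=O)OC(C(=C)O[Si](C)(C)C(C)(C)C)=C(OC)[O-].[Li+] | intermediate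
6 | 3-[(tert-butyldimethylsilyl)oxy]-1-methoxy-1-[(trimethylsilyl)oxy]buta-1,3-dien-2-yl 2,4-bis[(tert-butyldimethylsilyl)oxy]-6-propylbenzoate | CCCc1cc(O[Si](C)(C)C(C)(C)C)cc(O[Si](C)(C)C(C)(C)C)c1C(=O)OC(C(=C)O[Si](C)(C)C(C)(C)C)=C(OC)O[Si](C)(C)C | intermediate
7 | hex-2-ynoic acid | CCCC#CC(=O)O | starting material
8 | benzyl hex-2-ynoate | CCCC#CC(=O)OCc1ccccc1 | intermediate
9 | benzyl 5-({2,4-bis[(tert-butyldimethylsilyl)oxy]-6-propylbenzoyl}oxy)-4-[(tert-butyldimethylsilyl)oxy]-6-methoxy-2-propyl-6-[(trimethylsilyl)oxy]cyclohexa-1,4-diene-1-carboxylate (racemic) | CCCC1=C(C(=O)OCc2ccccc2)C(OC)(O[Si](C)(C)C)C(OC(=O)c2c(CCC)cc(O[Si](C)(C)C(C)(C)C)cc2O[Si](C)(C)C(C)(C)C)=C(O[Si](C)(C)C(C)(C)C)C1 | intermediate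
10 | benzyl 3-({2,4-bis[(tert-butyldimethylsilyl)oxy]-6-propylbenzoyl}oxy)-4-[(tert-butyldimethylsilyl)oxy]-6-propyl-2-[(trimethylsilyl)oxy]benzoate | CCCc1cc(O[Si](C)(C)C(C)(C)C)c(OC(=O)c2c(CCC)cc(O[Si](C)(C)C(C)(C)C)cc2O[Si](C)(C)C(C)(C)C)c(O[Si](C)(C)C)c1C(=O)OCc1ccccc1 | intermediate
11 | benzyl 3-({2,4-bis[(tert-butyldimethylsilyl)oxy]-6-propylbenzoyl}oxy)-4-[(tert-butyldimethylsilyl)oxy]-2-hydroxy-6-propylbenzoate | CCCc1cc(O[Si](C)(C)C(C)(C)C)c(OC(=O)c2c(CCC)cc(O[Si](C)(C)C(C)(C)C)cc2O[Si](C)(C)C(C)(C)C)c(O)c1C(=O)OCc1ccccc1 | intermediate
12 | benzyl 3-({2,4-bis[(tert-butyldimethylsilyl)oxy]-6-propylbenzoyl}oxy)-4-[(tert-butyldimethylsilyl)oxy]-2-methoxy-6-propylbenzoate | CCCc1cc(O[Si](C)(C)C(C)(C)C)c(OC(=O)c2c(CCC)cc(O[Si](C)(C)C(C)(C)C)cc2O[Si](C)(C)C(C)(C)C)c(OC)c1C(=O)OCc1ccccc1 | intermediate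
13 | benzyl 3-[(2,4-dihydroxy-6-propylbenzoyl)oxy]-4-hydroxy-2-methoxy-6-propylbenzoate | CCCc1cc(O)c(OC(=O)c2c(CCC)cc(O)cc2O)c(OC)c1C(=O)OCc1ccccc1 | intermediate
14 | 3-[(2,4-dihydroxy-6-propylbenzoyl)oxy]-4-hydroxy-2-methoxy-6-propylbenzoic acid | CCCc1cc(O)cc(O)c1C(=O)Oc1c(O)cc(CCC)c(C(=O)O)c1OC | target

## Step count and least certain steps

Total steps: 8. Longest linear sequence: 7 (steps 1, 2, 3, 5, 6, 7, 8).

**Step 5 (key step).**
- Risk: the cycloaddition may be too slow. A β-alkyl alkynoate is a weak dienophile. The diene is fully substituted at one terminus, and its bulky, weakly withdrawing aroyloxy group raises the energy of the s-cis conformer.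
- Consequence: thermal decay of the silyl ketene acetal (silyl migration to carbon, desilylation by the liberated methanol) may then outrun ring formation.
- Fallback: it sets out from 6 and changes the two-carbon partner from an alkyne to a cumulene. Benzyl hexa-2,3-dienoate F1 is made by the Wittig-type reaction of benzyl (triphenylphosphoranylidene)acetate with butanoyl chloride and Et3N. It reacts across its C2–C3 double bond.
- Its sp-hybridised central carbon is unhindered and more electrophilic, so addition should proceed near room temperature with the same orientation (diene CH2 to the central carbon).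
- The propylidene cycloadduct F2 loses methanol, and its exocyclic double bond moves into the ring by prototropy. The fallback comes back to the route at 10, which the same work-up turns into 11.

**Step 1.**
- Risk: the displacement may be sluggish because the chelated carboxylate is a weak nucleophile. Slow reaction gives time for enolisation and self-condensation of the chloro keto ester, or for alkylation at the C4 phenol of ring A.
- Fallback: it sets out from 1 and replaces substitution by carbenoid O–H insertion. Methyl 2-diazo-3-oxobutanoate F3 is made from methyl acetoacetate by Regitz diazo transfer with 4-acetamidobenzenesulfonyl azide and Et3N. It is decomposed with catalytic Rh2(OAc)4 in CH2Cl2 in the presence of 1.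
- The most acidic O–H reacts first and no base is present. The fallback comes back to the route at 3.

**Step 3.**
- Risk: deprotonation may go astray, either to the benzylic CH2 of the ring A propyl group (lateral metalation beside the ester) or only slowly with one geometric isomer of 4.
- Further risks: dienolate 5 may attack the aroyl carbonyl group (an acyl shift from oxygen to carbon), and the product may hydrolyse on handling.
- Fallback: it sets out from 1 and fixes the terminal methylene group before the ester oxygen arrives. F3 is silylated at its only enolisable position (TBSOTf, Et3N) to methyl 3-[(tert-butyldimethylsilyl)oxy]-2-diazobut-3-enoate F4.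
- Rh2(OAc)4-catalysed O–H insertion of 1 at the carbenoid carbon gives methyl 3-[(tert-butyldimethylsilyl)oxy]-2-[(2,4-dihydroxy-6-propylbenzoyl)oxy]but-3-enoate F5. TBSOTf with 2,6-lutidine then caps the two phenols to give the tris-silyl but-3-enoate F6.
- The remaining C2–H is flanked by the ester, acyloxy and vinyl groups and is far more acidic than any benzylic hydrogen. It is removed with LiN(SiMe3)2 at −78 °C in the presence of TMSCl. The fallback comes back to the route at 6.

## Further compounds

F1 | step 5 | benzyl hexa-2,3-dienoate (racemic) | CCC=C=CC(=O)OCc1ccccc1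
F2 | step 5 | benzyl 3-({2,4-bis[(tert-butyldimethylsilyl)oxy]-6-propylbenzoyl}oxy)-4-[(tert-butyldimethylsilyl)oxy]-2-methoxy-6-propylidene-2-[(trimethylsilyl)oxy]cyclohex-3-ene-1-carboxylate (mixture of stereoisomers) | CCC=C1CC(O[Si](C)(C)C(C)(C)C)=C(OC(=O)c2c(CCC)cc(O[Si](C)(C)C(C)(C)C)cc2O[Si](C)(C)C(C)(C)C)C(OC)(O[Si](C)(C)C)C1C(=O)OCc1ccccc1
F3 | step 1 | methyl 2-diazo-3-oxobutanoate | COC(=O)C(=[N+]=[N-])C(C)=O
F4 | step 3 | methyl 3-[(tert-butyldimethylsilyl)oxy]-2-diazobut-3-enoate | COC(=O)C(=[N+]=[N-])C(=C)O[Si](C)(C)C(C)(C)C
F5 | step 3 | methyl 3-[(tert-butyldimethylsilyl)oxy]-2-[(2,4-dihydroxy-6-propylbenzoyl)oxy]but-3-enoate (racemic) | CCCc1cc(O)cc(O)c1C(=O)OC(C(=O)OC)C(=C)O[Si](C)(C)C(C)(C)C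
F6 | step 3 | methyl 2-({2,4-bis[(tert-butyldimethylsilyl)oxy]-6-propylbenzoyl}oxy)-3-[(tert-butyldimethylsilyl)oxy]but-3-enoate (racemic) | CCCc1cc(O[Si](C)(C)C(C)(C)C)cc(O[Si](C)(C)C(C)(C)C)c1C(=O)OC(C(=O)OC)C(=C)O[Si](C)(C)C(C)(C)C
A1 | alternative 1 | 2,4-bis(benzyloxy)-6-propylbenzoic acid | CCCc1cc(OCc2ccccc2)cc(OCc2ccccc2)c1C(=O)O
A2 | alternative 1 | benzyl 4-(benzyloxy)-3-hydroxy-2-methoxy-6-propylbenzoate | CCCc1cc(OCc2ccccc2)c(O)c(OC)c1C(=O)OCc1ccccc1
A3 | alternative 1 | benzyl 4-(benzyloxy)-3-{[2,4-bis(benzyloxy)-6-propylbenzoyl]oxy}-2-methoxy-6-propylbenzoate | CCCc1cc(OCc2ccccc2)cc(OCc2ccccc2)c1C(=O)Oc1c(OCc2ccccc2)cc(CCC)c(C(=O)OCc2ccccc2)c1OC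
A4 | alternative 2 | benzyl 2,4-dioxo-6-propylcyclohexane-1-carboxylate (mixture of stereoisomers and tautomers) | CCCC1CC(=O)CC(=O)C1C(=O)OCc1ccccc1
A5 | alternative 2 | benzyl 3-diazo-2,4-dioxo-6-propylcyclohexane-1-carboxylate (mixture of stereoisomers) | CCCC1CC(=O)C(=[N+]=[N-])C(=O)C1C(=O)OCc1ccccc1
A6 | alternative 2 | benzyl 3-{[2,4-bis(benzyloxy)-6-propylbenzoyl]oxy}-2,4-dioxo-6-propylcyclohexane-1-carboxylate (mixture of stereoisomers and tautomers) | CCCC1CC(=O)C(OC(=O)c2c(CCC)cc(OCc3ccccc3)cc2OCc2ccccc2)C(=O)C1C(=O)OCc1ccccc1
A7 | alternative 3 | 1,2-bis(benzyloxy)-5-chloro-3-methoxybenzene | COc1cc(Cl)cc(OCc2ccccc2)c1OCc1ccccc1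
A8 | alternative 3 | 4,5-bis(benzyloxy)-3-methoxybenzyne | COC1=C(OCc2ccccc2)C(OCc2ccccc2)=CC#C1
A9 | alternative 3 | 3,4-bis(benzyloxy)-2-methoxy-6-propylbenzoic acid | CCCc1cc(OCc2ccccc2)c(OCc2ccccc2)c(OC)c1C(=O)O
A10 | alternative 3 | 2,3-bis(benzyloxy)-4-methoxy-6-propylbenzoic acid | CCCc1cc(OC)c(OCc2ccccc2)c(OCc2ccccc2)c1C(=O)O
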